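The oxolane ring is traced back to a 2,5-dihydrofuran and that ring to a vinyl oxirane. The feature exploited is ring oxygen O1, which ties benzylic C2 to the unsubstituted methylene C5. O1 can first be installed enantioselectively as a C2–C3 epoxide and later be shifted from C3 to C5. In one operation a copper catalyst cleaves C3–O, forms O1–C5, closes the five-membered ring and leaves a C3=C4 alkene, while C2–O and its configuration persist. The precursor is the silyl ether of a (2R,3R)-3-aryl-2-vinyloxiran-2-ylmethanol, obtained by tartrate-controlled epoxidation of a 2-vinylcinnamyl alcohol. Hydroboration and inversion at C4 then set C3 and C4.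

Key step: step 6

Remark: atom labels follow the oxolane ring of the target (O1, aryl-bearing C2, C3, carbinol C4, methylene C5; C6 is the exocyclic CH2O carbon). The C2 descriptor is R in the oxiranes and the dihydrofuran and S in all oxolanes through CIP priorities only, with the spatial arrangement unchanged.

Step 1
Reactants: 1 (E)-3,4-dimethoxycinnamaldehyde
Product: 3 (Z)-2-bromo-3-(3,4-dimethoxyphenyl)prop-2-enal, via dibromo aldehyde 2 (not isolated)
Conditions: Br2 (1.0 equiv), CH2Cl2, −78 → 0 °C; then Et3N (1.5 equiv), 0 °C → rt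
Reagents that add atoms: bromine, BrBr
Why: Bromination–dehydrobromination: the aryl-activated C=C should take up bromine faster than the ring is substituted when one equivalent is used cold, and amine-induced E1cB loss of HBr through the acidic α-hydrogen should give the more stable Z bromoenal, in which aryl and formyl remain trans.

Step 2
Reactants: 3 (Z)-2-bromo-3-(3,4-dimethoxyphenyl)prop-2-enal
Product: 4 (Z)-2-bromo-3-(3,4-dimethoxyphenyl)prop-2-en-1-ol
Conditions: NaBH4, MeOH, 0 °C
Reagents that add atoms: none
Why: Borohydride 1,2-reduction of the aldehyde is much faster than any attack on the alkenyl bromide, so the Z geometry and the C–Br bond are kept.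

Step 3
Reactants: 4 (Z)-2-bromo-3-(3,4-dimethoxyphenyl)prop-2-en-1-ol; 5 vinylboronic acid pinacol ester
Product: 6 (2E)-2-[(3,4-dimethoxyphenyl)methylidene]but-3-en-1-ol
Conditions: PdCl2(dppf) (3 mol %), K2CO3 (2 equiv), 1,4-dioxane–H2O, 70 °C
Reagents that add atoms: none
Why: Suzuki–Miyaura coupling of an alkenyl bromide proceeds with retention of alkene geometry and tolerates the free hydroxyl group, so the vinyl group ends cis to the aryl group and the hydroxymethyl group trans to it (E dienol).

Step 4
Reactants: 6 (2E)-2-[(3,4-dimethoxyphenyl)methylidene]but-3-en-1-ol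
Product: 7 [(2R,3R)-3-(3,4-dimethoxyphenyl)-2-ethenyloxiran-2-yl]methanol
Conditions: Ti(OiPr)4 (10 mol %), D-(−)-diisopropyl tartrate (12 mol %), t-BuOOH (2 equiv, decane), 4 Å MS, CH2Cl2, −25 °C; NaOH/brine work-up, Et3N-deactivated silica
Reagents that add atoms: tert-butyl hydroperoxide, CC(C)(C)OO
Why: Sharpless asymmetric epoxidation: the titanium tartrate complex is anchored by the C6 hydroxyl group and so oxidises only the allylic trisubstituted alkene (the vinyl group is homoallylic and less electron-rich), and the D-(−)-tartrate delivers oxygen syn to the face that makes both oxirane carbons R, as known for E 2-substituted cinnamyl alcohols, which fixes the C2 configuration of the target.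

Step 5
Reactants: 7 [(2R,3R)-3-(3,4-dimethoxyphenyl)-2-ethenyloxiran-2-yl]methanol
Product: 8 tert-butyl{[(2R,3R)-3-(3,4-dimethoxyphenyl)-2-ethenyloxiran-2-yl]methoxy}dimethylsilane (aryl cis to vinyl)
Conditions: TBSCl (1.2 equiv), imidazole (2.5 equiv), CH2Cl2, 0 °C
Reagents that add atoms: tert-butyldimethylsilyl chloride, CC(C)(C)[Si](C)(C)Cl
Why: Imidazole-promoted silylation of the primary alcohol runs under mildly basic conditions that leave the acid-labile oxirane intact, and the silyl ether is a non-participating, weakly coordinating group for the next step.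

Step 6
Reactants: 8 tert-butyl{[(2R,3R)-3-(3,4-dimethoxyphenyl)-2-ethenyloxiran-2-yl]methoxy}dimethylsilane
Product: 9 tert-butyl{[(2R)-2-(3,4-dimethoxyphenyl)-2,5-dihydrofuran-3-yl]methoxy}dimethylsilane
Conditions: Cu(hfacac)2 (5 mol %), toluene (0.1 M), 100 °C, sealed tube, Ar, base-washed glassware
Reagents that add atoms: none
Why: The copper chelate (as a soft, weak Lewis acid, or after in situ reduction as monovalent copper hexafluoroacetylacetonate) engages the oxirane oxygen and the adjacent vinyl π-bond and breaks only the allylic C3–O bond, giving a copper alkoxide on C2 tethered to a C3–C4–C5 allyl unit (allyl cation or allylcopper), after which C–O bond formation at the terminus C5 gives O1–C5 and the C3=C4 double bond. The closest known reaction type is the copper-catalysed ring expansion of vinyl oxiranes to 2,5-dihydrofurans, a formal 1,3-oxygen shift of SN2' topology. The one new ring (O1–C2–C3–C4–C5) closes in a formally 5-endo-trig mode on the allyl terminus, equivalent to reductive elimination from a six-membered oxacupracycle, and needs C5 cis to C2 about C3–C4, a geometry reached by rotation or by η3–η1 interconversion once C3–O is broken. No stereocentre is created: C3 becomes sp2 and C2 keeps its bond to oxygen, so the configuration set in step 4 is transferred unchanged (descriptor R in 9). The selectivity needed is cleavage of C3–O in preference to the benzylic C2–O bond, whose ionisation is assisted by the para methoxy group and would cause racemisation or a 1,2-shift to carbonyl compounds. It is secured by the tertiary and allylic nature of C3, by relief of the cis aryl/vinyl eclipsing strain, by binding of copper to the vinyl group next to C3, by the weakly acidic chelate in a non-polar, acid-free medium and by a silyl ether that cannot participate.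

Step 7
Reactants: 9 tert-butyl{[(2R)-2-(3,4-dimethoxyphenyl)-2,5-dihydrofuran-3-yl]methoxy}dimethylsilane
Product: 11 (2S,3R,4R)-3-[(tert-butyldimethylsilyloxy)methyl]-2-(3,4-dimethoxyphenyl)oxolan-4-ol, via oxolan-4-ylborane 10 (not isolated)
Conditions: BH3·THF (2 equiv), THF, 0 °C → rt; then NaOH, H2O2, 0 °C
Reagents that add atoms: hydrogen peroxide, OO; borane–tetrahydrofuran, B.C1CCOC1 (boron in 10 only)
Why: Hydroboration–oxidation: syn addition should put boron on the less substituted C4 and hydrogen on C3 from the face opposite the C2 aryl group, which pushes C6 cis to the aryl group (C3 R), and oxidation with retention gives the C4 hydroxyl trans to C6 (C4 R).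

Step 8
Reactants: 11 (2S,3R,4R)-3-[(tert-butyldimethylsilyloxy)methyl]-2-(3,4-dimethoxyphenyl)oxolan-4-ol
Product: 12 (2S,3S)-3-[(tert-butyldimethylsilyloxy)methyl]-2-(3,4-dimethoxyphenyl)oxolan-4-one
Conditions: Dess–Martin periodinane (1.3 equiv), pyridine (4 equiv), CH2Cl2, 0 °C → rt; crude product used at once
Reagents that add atoms: none
Why: Dess–Martin oxidation buffered with pyridine converts the secondary alcohol into the ketone under near-neutral conditions, which protects the enolisable C3 centre and the β-oxygen substituents.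

Step 9
Reactants: 12 (2S,3S)-3-[(tert-butyldimethylsilyloxy)methyl]-2-(3,4-dimethoxyphenyl)oxolan-4-one
Product: 13 (2S,3R,4S)-3-[(tert-butyldimethylsilyloxy)methyl]-2-(3,4-dimethoxyphenyl)oxolan-4-ol (all-cis)
Conditions: LiBH(s-Bu)3 (1.2 equiv), THF, −78 °C; then NaOH, H2O2, 0 °C
Reagents that add atoms: none
Why: Bulky trialkylborohydride reduction: hydride should reach the C4 carbonyl from the face opposite the cis-disposed C6 and aryl substituents, faster than enolisation at −78 °C, so the new hydroxyl group is cis to C6 (C4 S).

Step 10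
Reactants: 13 (2S,3R,4S)-3-[(tert-butyldimethylsilyloxy)methyl]-2-(3,4-dimethoxyphenyl)oxolan-4-ol
Product: 14 (2S,3R,4S)-2-(3,4-dimethoxyphenyl)-3-(hydroxymethyl)oxolan-4-ol
Conditions: Bu4NF (1.2 equiv), THF, 0 °C → rt
Reagents that add atoms: none
Why: Fluoride-induced Si–O cleavage frees the primary alcohol without touching the ring stereocentres, and a silyl shift to O4 during step 9 would be harmless because both silyl isomers give the same diol.

Step 11
Reactants: 14 (2S,3R,4S)-2-(3,4-dimethoxyphenyl)-3-(hydroxymethyl)oxolan-4-ol; 15 3,4-dimethoxybenzoyl chloride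
Product: 16 [(2S,3R,4S)-2-(3,4-dimethoxyphenyl)-4-hydroxyoxolan-3-yl]methyl 3,4-dimethoxybenzoate (target)
Conditions: 15 (1.05 equiv), 2,4,6-collidine (2 equiv), CH2Cl2, −20 → 0 °C
Reagents that add atoms: none
Why: Chemoselective acylation: the unhindered primary C6 hydroxyl should react with one equivalent of the aroyl chloride at low temperature much faster than the secondary C4 hydroxyl on the crowded all-cis face, and the primary ester is also the thermodynamically preferred regioisomer.

Compound list
1 | (E)-3-(3,4-dimethoxyphenyl)prop-2-enal (3,4-dimethoxycinnamaldehyde) | COc1ccc(/C=C/C=O)cc1OC | starting material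
2 | 2,3-dibromo-3-(3,4-dimethoxyphenyl)propanal (racemic, diastereomer mixture) | O=CC(Br)C(Br)c1ccc(OC)c(OC)c1 | intermediate
3 | (Z)-2-bromo-3-(3,4-dimethoxyphenyl)prop-2-enal | O=C/C(Br)=C/c1ccc(OC)c(OC)c1 | intermediate
4 | (Z)-2-bromo-3-(3,4-dimethoxyphenyl)prop-2-en-1-ol | OC/C(Br)=C/c1ccc(OC)c(OC)c1 | intermediate
5 | vinylboronic acid pinacol ester | C=CB1OC(C)(C)C(C)(C)O1 | starting material
6 | (2E)-2-[(3,4-dimethoxyphenyl)methylidene]but-3-en-1-ol | OC/C(C=C)=C/c1ccc(OC)c(OC)c1 | intermediate
7 | [(2R,3R)-3-(3,4-dimethoxyphenyl)-2-ethenyloxiran-2-yl]methanol | C=C[C@]1(CO)O[C@@H]1c1ccc(OC)c(OC)c1 | intermediate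
8 | tert-butyl{[(2R,3R)-3-(3,4-dimethoxyphenyl)-2-ethenyloxiran-2-yl]methoxy}dimethylsilane | C=C[C@]1(CO[Si](C)(C)C(C)(C)C)O[C@@H]1c1ccc(OC)c(OC)c1 | intermediate
9 | tert-butyl{[(2R)-2-(3,4-dimethoxyphenyl)-2,5-dihydrofuran-3-yl]methoxy}dimethylsilane | CC(C)(C)[Si](C)(C)OCC1=CCO[C@@H]1c1ccc(OC)c(OC)c1 | intermediate
10 | [2-(3,4-dimethoxyphenyl)-3-(tert-butyldimethylsilyloxymethyl)oxolan-4-yl]borane, BH2 on C4 trans to C6 and to the aryl group | CC(C)(C)[Si](C)(C)OC[C@@H]1[C@@H](B)CO[C@@H]1c1ccc(OC)c(OC)c1 | intermediate
11 | (2S,3R,4R)-3-[(tert-butyldimethylsilyloxy)methyl]-2-(3,4-dimethoxyphenyl)oxolan-4-ol (target numbering; C6 cis to aryl, OH trans to both) | CC(C)(C)[Si](C)(C)OC[C@@H]1[C@@H](O)CO[C@@H]1c1ccc(OC)c(OC)c1 | intermediate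
12 | (2S,3S)-3-[(tert-butyldimethylsilyloxy)methyl]-2-(3,4-dimethoxyphenyl)oxolan-4-one (target numbering; C6 cis to aryl) | CC(C)(C)[Si](C)(C)OC[C@@H]1C(=O)CO[C@@H]1c1ccc(OC)c(OC)c1 | intermediate
13 | (2S,3R,4S)-3-[(tert-butyldimethylsilyloxy)methyl]-2-(3,4-dimethoxyphenyl)oxolan-4-ol (target numbering; all-cis) | CC(C)(C)[Si](C)(C)OC[C@@H]1[C@H](O)CO[C@@H]1c1ccc(OC)c(OC)c1 | intermediate
14 | (2S,3R,4S)-2-(3,4-dimethoxyphenyl)-3-(hydroxymethyl)oxolan-4-ol (target numbering; all-cis) | OC[C@@H]1[C@H](O)CO[C@@H]1c1ccc(OC)c(OC)c1 | intermediate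
15 | 3,4-dimethoxybenzoyl chloride | COc1ccc(C(Cl)=O)cc1OC | starting material
16 | [(2S,3R,4S)-2-(3,4-dimethoxyphenyl)-4-hydroxyoxolan-3-yl]methyl 3,4-dimethoxybenzoate | COc1ccc(C(=O)OC[C@@H]2[C@H](O)CO[C@@H]2c2ccc(OC)c(OC)c2)cc1OC | target

Total step count: 11. Longest linear sequence: 11 steps (1 → 16).

Steps most likely to fail

**Step 6.**
- What may go wrong: heterolysis of the benzylic C2–O bond, assisted by the para methoxy group, may compete. This would erode enantiopurity or cause a 1,2-shift to carbonyl compounds. The allyl intermediate may also stay in the rotamer that cannot close.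
- Fallback, from 8 back to 9: O1–C5 is made by etherification and the ring is closed by olefin metathesis.
- SmI2 in THF–MeOH at −78 °C opens the vinyl oxirane reductively at the allylic C3–O bond with alkene transposition, a known reaction of vinyl oxiranes that leaves C2–O alone. It should give (1R)-2-[(tert-butyldimethylsilyloxy)methyl]-1-(3,4-dimethoxyphenyl)but-2-en-1-ol F1 as an E/Z mixture.
- NaH and allyl bromide in THF at 0 °C convert it into the allyl ether (1R)-1-(allyloxy)-2-[(tert-butyldimethylsilyloxy)methyl]-1-(3,4-dimethoxyphenyl)but-2-ene F2.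
- Ring-closing metathesis with second-generation Grubbs catalyst (CH2Cl2, 40 °C) joins C3 to the internal allyl carbon. Both alkene isomers converge on 9.

**Step 4.**
- What may go wrong: titanium may promote opening of the freshly formed electron-rich benzylic, tertiary allylic oxirane by alcohol or hydroperoxide, or catalyst turnover may be slow.
- Fallback, from 6 back to 8: the order of the two steps is reversed and the metal is removed.
- Compound 6 is silylated (TBSCl, imidazole, CH2Cl2) to tert-butyl{[(2E)-2-(3,4-dimethoxybenzylidene)but-3-en-1-yl]oxy}dimethylsilane F3.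
- F3 undergoes a Shi epoxidation: D-fructose-derived ketone, Oxone (2KHSO5·KHSO4·K2SO4), K2CO3 buffer at about pH 10.5, MeCN–dimethoxymethane–H2O, 0 °C.
- The chiral dioxirane is known to pick the more electron-rich, more substituted alkene of conjugated dienes. With trans-disubstituted and trisubstituted styrenes it gives the R,R sense required, so 8 should result directly.

**Step 8.**
- What may go wrong: the ketone may enolise towards C3, which would destroy the cis C2/C3 relationship, or it may undergo β-elimination of the silyloxy group or of the ring oxygen.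
- Fallback, from 11 back to 13, replacing steps 8 and 9: the hydroxyl group is inverted without passing through a carbonyl group.
- Mitsunobu reaction of 11 (4-nitrobenzoic acid, PPh3, diisopropyl azodicarboxylate, toluene, 0 °C → rt) should give, by SN2 displacement at C4, the all-cis 4-nitrobenzoate ester of 13 at O4 F4.
- Methanolysis (K2CO3, MeOH, 0 °C) then gives 13.

Further compounds
F1 | step 6 | (1R)-2-[(tert-butyldimethylsilyloxy)methyl]-1-(3,4-dimethoxyphenyl)but-2-en-1-ol (E/Z mixture) | CC=C(CO[Si](C)(C)C(C)(C)C)[C@H](O)c1ccc(OC)c(OC)c1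
F2 | step 6 | (1R)-1-(allyloxy)-2-[(tert-butyldimethylsilyloxy)methyl]-1-(3,4-dimethoxyphenyl)but-2-ene (E/Z mixture) | CC=C(CO[Si](C)(C)C(C)(C)C)[C@H](OCC=C)c1ccc(OC)c(OC)c1
F3 | step 4 | tert-butyl{[(2E)-2-(3,4-dimethoxybenzylidene)but-3-en-1-yl]oxy}dimethylsilane | CC(C)(C)[Si](C)(C)OC/C(C=C)=C/c1ccc(OC)c(OC)c1
F4 | step 8 | all-cis 4-nitrobenzoate ester of 13 at O4 | CC(C)(C)[Si](C)(C)OC[C@@H]1[C@H](OC(=O)c2ccc(cc2)[N+](=O)[O-])CO[C@@H]1c1ccc(OC)c(OC)c1
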